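Raising the racemization catalyst is not the route to more conversion by 15 min in this flask; a balance on the limiting reagent gives the conversion to expect.

| flask | left-handed substrate | right-handed substrate | reagent | racemization catalyst | precatalyst | remark | time |
|---|---|---|---|---|---|---|---|
| elm | 0.0050 M | 0.0050 M | 0.0125 M | 50 µM | 5 µM | run made earlier |  |
| ash | 0.0050 M | 0.0050 M | 0.0125 M | 75 µM | 5 µM | run made earlier |  |
| flask | 0.0050 M | 0.0050 M | 0.0125 M | 100 µM | 5.0 µM |  | 15 min |

| run | time / min | left-handed substrate / % | right-handed substrate / % |
|---|---|---|---|
| elm | 1.33 | 46.5 | 47.3 |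
| elm | 4.00 | 41.3 | 41.5 |
| elm | 8.00 | 34.7 | 34.8 |
| elm | 10.0 | 33.3 | 33.7 |
| elm | 15.0 | 28.2 | 27.6 |
| ash | 1.33 | 46.9 | 46.7 |
| ash | 4.00 | 40.6 | 42.0 |
| ash | 8.00 | 35.0 | 35.1 |
| ash | 10.0 | 31.6 | 32.9 |
| ash | 15.0 | 27.3 | 27.2 |

(each reading ± 0.5 percentage points)

1. part of the left-handed substrate and right-handed substrate charged together that has reacted at 15 min
2. excess of left-handed product over right-handed product in the product at 15 min
3. excess of right-handed substrate over left-handed substrate among what is left of the two at 15 min

- free catalyst is single-handed; left-handed substrate and right-handed substrate are mirror images of each other, charged as a racemate, each of them at the stated concentration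
- an excess is the difference of the two amounts in percent of their sum
- an excess is below zero if the other one leads

The two substrates together, charged at 0.0100 M, are the limiting reagent, less than the 0.0125 M of reagent. Taking one reagent per substrate consumed and a rate proportional to [substrates][reagent], the logarithm of [reagent]/[substrates], counted from its starting value and divided by time and by the reagent's excess over the substrates, is a constant k, the pair constant. The last readings give 3.92 M⁻¹ min⁻¹ in elm and 4.12 M⁻¹ min⁻¹ in ash, so k is read as 4.02 M⁻¹ min⁻¹, with 0.5 percentage points of scatter on each reading.

Racemization catalyst comes first. If k followed it, ash would show 1.50 times the k of elm, but it shows 1.05 times, so k is carried over to the 100 µM of the flask as an estimate. Precatalyst stands at 5.0 µM in the flask, as in elm and ash, so k carries over. Reagent stands at 0.0125 M in the flask, as in elm and ash, so the balance gives my own c of 44.9%. It speaks of the sum and gives neither excess.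

The forecast holds c at 45%, eS at 0.3% and eP at 40%, a weak guess: “Neither the racemization rate nor the selectivity is separately known”.

The flask gives c 45.0%, eS 0.250% and eP 74.4%, which is 34 points above the forecast.

    reagent + free catalyst + left-handed substrate → free catalyst + left-handed product (k = 24000 M⁻² s⁻¹)
    reagent + free catalyst + right-handed substrate → free catalyst + right-handed product (k = 3500 M⁻² s⁻¹)
    left-handed substrate + racemization catalyst ⇌ right-handed substrate + racemization catalyst, rate k3*[racemization catalyst]*[left-handed substrate] forward; the back reaction follows from the equilibrium constant (k = 19000 M⁻¹ s⁻¹)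
    free catalyst → spent catalyst (k = 3.10 × 10⁻⁵ s⁻¹)
    2 racemization catalyst ⇌ resting dimer, settled at all times (K = 2.70 × 10⁶ M⁻¹)
    precatalyst → free catalyst (k = 0.240 s⁻¹)

Through the same balance, the c of the flask returns k of 4.04 M⁻¹ min⁻¹. The neighbouring flask changes the reagent to 0.031 M, with the other charges and the time held, and k of 4.02 M⁻¹ min⁻¹ then gives c of 79.0%. That neighbour stands at c 79.0%, with eP 74.2%.

Readings and results were computed from invented constants; scatter was added.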